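**Plan**

- Retrosynthetic cuts: C11=C13 and C7–C11 together (olefination and epoxide opening of a phosphonoacetate carried on O6), C4=C5 (ring-closing metathesis), the O8 acyl bond, C6–C7 (alkynylation of acrolein), and C8–C9 with C9–C10 (carbonylative coupling).
- Forward order: iodo-enal acetal (C1–C4, C10, C14, C15) → ynone (adds C7–C9) → dienynol (adds C5, C6) → (E)-allylic alcohol → erythro trans-epoxy alcohol → phosphonoacetate → γ-lactone with exocyclic methylene → C8 ester → ten-membered ring → deprotection.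
- Enabling feature: in the lactone ring (O–C12–C11–C7–C6) C11 is the α-carbon of the C12 carbonyl and C7 lies between the oxygen-bearing C6 and C8. An ester on O6 holds a phosphonate-stabilised C11 carbanion five atoms from C7, and a C7–C8 trans-epoxide makes C7 the electrophile whose opening leaves the C8 hydroxyl.
- Stereochemistry: C9 from CBS reduction; C6 from Zn–ProPhenol alkynylation; C7 and C8 from matched Sharpless epoxidation followed by SN2 inversion at C7 with retention at C8; the side chain from (S)-2-methylbutanoic anhydride.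
- Alkene geometry: C1=C10 from the (Z)-α-iodoenal; C4=C5 cis from ring closure in the ten-membered ring.

Key step: step 11

Remark: locants C1–C15 are the germacrane ones (ring C1–C10; lactone C6–O–C12(=O)–C11(=C13)–C7; C14 formyl carbon; C15 methyl). CIP descriptors change along the route with substituent priorities; the spatial arrangement is that of the SMILES.

**Route**

Step 1
Reactants: 1 2-methylhexa-1,5-diene; 2 (E)-but-2-enal
Product: 3 (2E)-6-methylhepta-2,6-dienal
Conditions: second-generation Grubbs catalyst (2 mol%), 2 (3 equiv), CH2Cl2, 40 °C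
Reagents that add atoms: none
Why: Olefin cross-metathesis of the monosubstituted alkene with an enal partner should give the (E)-enal, the 1,1-disubstituted alkene being too hindered to compete.

Step 2
Reactants: 3 (2E)-6-methylhepta-2,6-dienal
Product: 4 (2Z)-2-iodo-6-methylhepta-2,6-dienal
Conditions: I2, K2CO3, DMAP (cat.), THF/H2O, rt
Reagents that add atoms: iodine II
Why: α-Iodination of an enal by the Baylis–Hillman-type sequence (DMAP addition, iodination of the enolate, E1cB loss of DMAP) should give the (Z)-iodide with the formyl group trans to the chain, which fixes the C1=C10 geometry.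

Step 3
Reactants: 4 (2Z)-2-iodo-6-methylhepta-2,6-dienal
Product: 5 2-[(1Z)-1-iodo-5-methylhexa-1,5-dien-1-yl]-1,3-dioxolane
Conditions: 1,2-bis(trimethylsilyloxy)ethane, TMSOTf (cat.), CH2Cl2, −78 °C
Reagents that add atoms: 1,2-bis(trimethylsilyloxy)ethane C[Si](C)(C)OCCO[Si](C)(C)C
Why: Noyori acetalization under kinetic, aprotic conditions should mask C14 without moving or isomerizing the double bond.

Step 4
Reactants: 5 2-[(1Z)-1-iodo-5-methylhexa-1,5-dien-1-yl]-1,3-dioxolane; 6 ethynyltrimethylsilane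
Product: 7 (4Z)-4-(1,3-dioxolan-2-yl)-8-methyl-1-(trimethylsilyl)nona-4,8-dien-1-yn-3-one
Conditions: PdCl2(PPh3)2 (cat.), CuI (cat.), Et3N, CO (1 atm), THF, rt
Reagents that add atoms: carbon monoxide [C-]#[O+]
Why: Carbonylative Sonogashira coupling: oxidative addition with retention of alkene geometry, CO insertion into the alkenyl–palladium bond and capture of the acyl complex by the alkyne should give the ynone, C9 coming from CO.

Step 5
Reactants: 7 (4Z)-4-(1,3-dioxolan-2-yl)-8-methyl-1-(trimethylsilyl)nona-4,8-dien-1-yn-3-one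
Product: 9 (3R,4E)-4-(1,3-dioxolan-2-yl)-8-methylnona-4,8-dien-1-yn-3-ol, via silylalkynyl carbinol 8 (not isolated)
Conditions: (S)-2-methyl-CBS-oxazaborolidine (0.2–1 equiv), catecholborane, CH2Cl2, −78 °C; then MeOH, K2CO3, rt
Reagents that add atoms: none
Why: CBS reduction with the alkynyl group as the small and the branched alkenyl group as the large substituent should set C9 (the antipodal catalyst is the remedy if the silyl group reverses the sense), catecholborane does not hydroborate the alkenes at this temperature, and basic methanol then cleaves the C(sp)–Si bond.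

Step 6
Reactants: 9 (3R,4E)-4-(1,3-dioxolan-2-yl)-8-methylnona-4,8-dien-1-yn-3-ol
Product: 10 tert-butyl{[(3R,4E)-4-(1,3-dioxolan-2-yl)-8-methylnona-4,8-dien-1-yn-3-yl]oxy}dimethylsilane
Conditions: TBSCl, imidazole, DMF, rt
Reagents that add atoms: tert-butyldimethylsilyl chloride CC(C)(C)[Si](C)(C)Cl
Why: Standard silylation protects O9 so that only O6 can later direct reduction and epoxidation and only O8 can later be acylated.

Step 7
Reactants: 10 tert-butyl{[(3R,4E)-4-(1,3-dioxolan-2-yl)-8-methylnona-4,8-dien-1-yn-3-yl]oxy}dimethylsilane; 11 prop-2-enal (acrolein)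
Product: 12 (3R,6R,7E)-6-[(tert-butyldimethylsilyl)oxy]-7-(1,3-dioxolan-2-yl)-11-methyldodeca-1,7,11-trien-4-yn-3-ol
Conditions: Me2Zn, (S,S)-ProPhenol (cat.), Ph3P=O (cat.), toluene, 0 °C
Reagents that add atoms: none
Why: Zinc–ProPhenol asymmetric alkynylation of an enal adds 1,2 and should set C6 under reagent control (the ligand antipode is taken if needed to obtain the 3R carbinol); the C9 centre is remote from the reacting carbon.

Step 8
Reactants: 12 (3R,6R,7E)-6-[(tert-butyldimethylsilyl)oxy]-7-(1,3-dioxolan-2-yl)-11-methyldodeca-1,7,11-trien-4-yn-3-ol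
Product: 13 (3R,4E,6R,7E)-6-[(tert-butyldimethylsilyl)oxy]-7-(1,3-dioxolan-2-yl)-11-methyldodeca-1,4,7,11-tetraen-3-ol
Conditions: NaAlH2(OCH2CH2OMe)2 (Red-Al), THF, 0 °C to rt
Reagents that add atoms: none
Why: Alkoxide-directed trans-hydroalumination of the propargylic alcohol should give the (E)-C7=C8 alkene only, the silyl ether and acetal being inert.

Step 9
Reactants: 13 (3R,4E,6R,7E)-6-[(tert-butyldimethylsilyl)oxy]-7-(1,3-dioxolan-2-yl)-11-methyldodeca-1,4,7,11-tetraen-3-ol
Product: 14 (1R)-1-[(2R,3S)-3-{(1S,2E)-1-[(tert-butyldimethylsilyl)oxy]-2-(1,3-dioxolan-2-yl)-6-methylhepta-2,6-dien-1-yl}oxiran-2-yl]prop-2-en-1-ol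
Conditions: Ti(OiPr)4 (0.2 equiv), D-(−)-diisopropyl tartrate (0.25 equiv), t-BuOOH, 4 Å MS, CH2Cl2, −20 °C
Reagents that add atoms: tert-butyl hydroperoxide CC(C)(C)OO
Why: Sharpless asymmetric epoxidation in its matched sense should deliver oxygen to the (E)-C7=C8 alkene of the 6R carbinol on the face that gives the erythro trans-epoxy alcohol, setting C7 and C8; the vinyl group is a much slower substrate, the C1=C10 alkene has no free allylic hydroxyl, and any C6 epimer from step 7 is the slow-reacting partner and stays behind.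

Step 10
Reactants: 14 the epoxy alcohol of step 9; 15 (diethoxyphosphoryl)acetic acid
Product: 16 (1R)-1-[(2R,3S)-3-{(1S,2E)-1-[(tert-butyldimethylsilyl)oxy]-2-(1,3-dioxolan-2-yl)-6-methylhepta-2,6-dien-1-yl}oxiran-2-yl]prop-2-en-1-yl (diethoxyphosphoryl)acetate
Conditions: DCC, DMAP (cat.), CH2Cl2, 0 °C to rt
Reagents that add atoms: none
Why: Steglich esterification of the only free hydroxyl installs the tether that carries C11, C12 and the phosphonate activating group.

Step 11
Reactants: 16 the epoxy phosphonoacetate of step 10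
Product: 18 (4R,5R)-4-[(1S,2S,3E)-2-[(tert-butyldimethylsilyl)oxy]-3-(1,3-dioxolan-2-yl)-1-hydroxy-7-methylocta-3,7-dien-1-yl]-5-ethenyl-3-methylideneoxolan-2-one, via α-phosphono lactone 17 (not isolated)
Conditions: LiN(SiMe3)2 (1.05 equiv), THF, −78 to 45 °C; then paraformaldehyde, 0 °C to rt
Reagents that add atoms: formaldehyde (as paraformaldehyde) C=O
Why: Proposed new method: LiN(SiMe3)2 forms the lithium-chelated phosphonoacetate carbanion at C11, which attacks the proximal epoxide carbon C7 from the side opposite the C7–O bond while the epoxide oxygen stays on C8; the closest known reaction types are the opening of epoxides by phosphonoacetate anions (first stage of the Wadsworth–Emmons cyclopropanation), the malonate–epoxide synthesis of γ-lactones and the intramolecular Michael/olefination of phosphonoacetates of γ-hydroxy enones, whereas the ester-tethered epoxide version is not established. The lactone ring (O–C12–C11–C7–C6) closes in the 5-exo-tet mode, which the phosphonate allows because its carbanion needs no coplanarity with the ring carbonyl. C7 is set by stereospecific SN2 inversion and C8 keeps the configuration given by the epoxidation, so the trans-epoxide next to the erythro C6 carbinol becomes the trans-fused lactone with the 8-hydroxyl on the required face. The alkoxide released is protonated at once by the far more acidic C11–H, and the phosphonate carbanion so regenerated is consumed by formaldehyde in a Horner–Wadsworth–Emmons olefination that gives the exocyclic methylene. The step needs attack at C7 over C8, carbon over oxygen alkylation, and no phosphoryl transfer to O8 or lactone migration to O8: the five-membered closure and the branched silyloxy-bearing C9 next to C8 favour C7, lithium chelation of both phosphonoenolate oxygens favours C-alkylation, and the carbanion resting state keeps the alkoxide concentration low and the lactone carbonyl non-electrophilic.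

Step 12
Reactants: 18 the hydroxy α-methylene lactone of step 11; 19 (2S)-2-methylbutanoic anhydride
Product: 20 (1S,2S,3E)-2-[(tert-butyldimethylsilyl)oxy]-3-(1,3-dioxolan-2-yl)-1-[(2R,3S)-2-ethenyl-4-methylidene-5-oxooxolan-3-yl]-7-methylocta-3,7-dien-1-yl (2S)-2-methylbutanoate
Conditions: Et3N, DMAP (cat.), CH2Cl2, 0 °C to rt
Reagents that add atoms: none
Why: DMAP-catalysed acylation of the only free hydroxyl (O8, unmasked in step 11 while O9 stays silylated) with the enantiopure anhydride should install the side chain without a site-selectivity problem.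

Step 13
Reactants: 20 the diene ester of step 12
Product: 21 (3aS,4S,5S,6E,10Z,11aR)-5-[(tert-butyldimethylsilyl)oxy]-6-(1,3-dioxolan-2-yl)-10-methyl-3-methylidene-2-oxo-2,3,3a,4,5,8,9,11a-octahydrocyclodeca[b]furan-4-yl (2S)-2-methylbutanoate
Conditions: second-generation Grubbs catalyst (10 mol%), 1,4-benzoquinone (cat.), toluene (1 mM), 80 °C
Reagents that add atoms: none
Why: Ring-closing metathesis between the C6 vinyl group and the 1,1-disubstituted C4 alkene should close the ten-membered ring with the ring-cis C4=C5 bond, the only geometry the ring tolerates next to the cis C1=C10 bond and the trans-fused lactone; the trisubstituted C1=C10 and electron-poor exocyclic alkenes are poor metathesis partners.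

Step 14
Reactants: 21 the protected macrocycle of step 13
Product: 22 (3aS,4S,5S,6E,10Z,11aR)-6-formyl-5-hydroxy-10-methyl-3-methylidene-2-oxo-2,3,3a,4,5,8,9,11a-octahydrocyclodeca[b]furan-4-yl (2S)-2-methylbutanoate (CNP0168436.1)
Conditions: aq. HF (48%), MeCN/H2O, 0 °C to rt
Reagents that add atoms: water O
Why: Aqueous HF should cleave the silyl ether and hydrolyse the enal dioxolane in one operation under acidic conditions, where O8-to-O9 acyl migration is slow and the methylene lactone and enal are stable.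

**Compound list**

1 | 2-methylhexa-1,5-diene | C=C(C)CCC=C | starting material
2 | (E)-but-2-enal | C/C=C/C=O | starting material
3 | (2E)-6-methylhepta-2,6-dienal | C=C(C)CC/C=C/C=O | intermediate
4 | (2Z)-2-iodo-6-methylhepta-2,6-dienal | C=C(C)CC/C=C(\I)C=O | intermediate
5 | 2-[(1Z)-1-iodo-5-methylhexa-1,5-dien-1-yl]-1,3-dioxolane | C=C(C)CC/C=C(\I)C1OCCO1 | intermediate
6 | ethynyltrimethylsilane | C#C[Si](C)(C)C | starting material
7 | (4Z)-4-(1,3-dioxolan-2-yl)-8-methyl-1-(trimethylsilyl)nona-4,8-dien-1-yn-3-one | C=C(C)CC/C=C(\C(=O)C#C[Si](C)(C)C)C1OCCO1 | intermediate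
8 | (3S,4E)-4-(1,3-dioxolan-2-yl)-8-methyl-1-(trimethylsilyl)nona-4,8-dien-1-yn-3-ol (not isolated) | C=C(C)CC/C=C(\[C@H](O)C#C[Si](C)(C)C)C1OCCO1 | intermediate
9 | (3R,4E)-4-(1,3-dioxolan-2-yl)-8-methylnona-4,8-dien-1-yn-3-ol | C=C(C)CC/C=C(\[C@H](O)C#C)C1OCCO1 | intermediate
10 | tert-butyl{[(3R,4E)-4-(1,3-dioxolan-2-yl)-8-methylnona-4,8-dien-1-yn-3-yl]oxy}dimethylsilane | C=C(C)CC/C=C(\[C@H](O[Si](C)(C)C(C)(C)C)C#C)C1OCCO1 | intermediate
11 | prop-2-enal (acrolein) | C=CC=O | starting material
12 | (3R,6R,7E)-6-[(tert-butyldimethylsilyl)oxy]-7-(1,3-dioxolan-2-yl)-11-methyldodeca-1,7,11-trien-4-yn-3-ol | C=C(C)CC/C=C(\[C@H](O[Si](C)(C)C(C)(C)C)C#C[C@H](O)C=C)C1OCCO1 | intermediate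
13 | (3R,4E,6R,7E)-6-[(tert-butyldimethylsilyl)oxy]-7-(1,3-dioxolan-2-yl)-11-methyldodeca-1,4,7,11-tetraen-3-ol | C=C[C@@H](O)/C=C/[C@@H](O[Si](C)(C)C(C)(C)C)/C(C1OCCO1)=C\CCC(C)=C | intermediate
14 | (1R)-1-[(2R,3S)-3-{(1S,2E)-1-[(tert-butyldimethylsilyl)oxy]-2-(1,3-dioxolan-2-yl)-6-methylhepta-2,6-dien-1-yl}oxiran-2-yl]prop-2-en-1-ol | C=C[C@@H](O)[C@H]1O[C@@H]1[C@@H](O[Si](C)(C)C(C)(C)C)/C(C2OCCO2)=C\CCC(C)=C | intermediate
15 | (diethoxyphosphoryl)acetic acid | CCOP(=O)(CC(=O)O)OCC | starting material
16 | (1R)-1-[(2R,3S)-3-{(1S,2E)-1-[(tert-butyldimethylsilyl)oxy]-2-(1,3-dioxolan-2-yl)-6-methylhepta-2,6-dien-1-yl}oxiran-2-yl]prop-2-en-1-yl (diethoxyphosphoryl)acetate | C=C[C@@H](OC(=O)CP(=O)(OCC)OCC)[C@H]1O[C@@H]1[C@@H](O[Si](C)(C)C(C)(C)C)/C(C2OCCO2)=C\CCC(C)=C | intermediate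
17 | diethyl {(4R,5R)-4-[(1S,2S,3E)-2-[(tert-butyldimethylsilyl)oxy]-3-(1,3-dioxolan-2-yl)-1-hydroxy-7-methylocta-3,7-dien-1-yl]-5-ethenyl-2-oxooxolan-3-yl}phosphonate (C3 epimers; formed as its lithium carbanion; not isolated) | CCOP(=O)(OCC)C1C(=O)O[C@H](C=C)[C@H]1[C@H](O)[C@@H](O[Si](C)(C)C(C)(C)C)/C(C2OCCO2)=C\CCC(C)=C | intermediate
18 | (4R,5R)-4-[(1S,2S,3E)-2-[(tert-butyldimethylsilyl)oxy]-3-(1,3-dioxolan-2-yl)-1-hydroxy-7-methylocta-3,7-dien-1-yl]-5-ethenyl-3-methylideneoxolan-2-one | C=C1C(=O)O[C@H](C=C)[C@H]1[C@H](O)[C@@H](O[Si](C)(C)C(C)(C)C)/C(C2OCCO2)=C\CCC(C)=C | intermediate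
19 | (2S)-2-methylbutanoic anhydride | CC[C@H](C)C(=O)OC(=O)[C@@H](C)CC | starting material
20 | (1S,2S,3E)-2-[(tert-butyldimethylsilyl)oxy]-3-(1,3-dioxolan-2-yl)-1-[(2R,3S)-2-ethenyl-4-methylidene-5-oxooxolan-3-yl]-7-methylocta-3,7-dien-1-yl (2S)-2-methylbutanoate | C=C1C(=O)O[C@H](C=C)[C@H]1[C@H](OC(=O)[C@@H](C)CC)[C@@H](O[Si](C)(C)C(C)(C)C)/C(C2OCCO2)=C\CCC(C)=C | intermediate
21 | (3aS,4S,5S,6E,10Z,11aR)-5-[(tert-butyldimethylsilyl)oxy]-6-(1,3-dioxolan-2-yl)-10-methyl-3-methylidene-2-oxo-2,3,3a,4,5,8,9,11a-octahydrocyclodeca[b]furan-4-yl (2S)-2-methylbutanoate | C=C1C(=O)O[C@@H]2/C=C(/C)CC/C=C(/C3OCCO3)[C@H](O[Si](C)(C)C(C)(C)C)[C@@H](OC(=O)[C@@H](C)CC)[C@@H]12 | intermediate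
22 | (3aS,4S,5S,6E,10Z,11aR)-6-formyl-5-hydroxy-10-methyl-3-methylidene-2-oxo-2,3,3a,4,5,8,9,11a-octahydrocyclodeca[b]furan-4-yl (2S)-2-methylbutanoate | C=C1C(=O)O[C@@H]2/C=C(/C)CC/C=C(/C=O)[C@H](O)[C@@H](OC(=O)[C@@H](C)CC)[C@@H]12 | target

**Step count**

Total steps: 14. Longest linear sequence: 14 steps (1 to 22).

**Steps most likely to fail**

1. Step 11 (proposed new method). What may go wrong: alkylation through a phosphonoenolate oxygen or at the distal epoxide carbon, phosphoryl migration to the freed alkoxide followed by cyclopropane closure, or silyl migration from O9 to O8 while the alkoxide exists. Fallback, known chemistry with a radical instead of an anionic ring closure, sets out from 14 and comes back at 20. O-Propargylation of 14 (NaH, propargyl bromide, THF) gives the propargyl ether of the epoxy alcohol F1. Cp2TiCl (trivalent titanium, made from Cp2TiCl2 and Zn in THF) opens the epoxide homolytically, and the C7 radical closes 5-exo-dig onto the alkyne to give the 3-methylidene-tetrahydrofuran alcohol F2. F2 already holds the C7–C11 bond, the exocyclic methylene and the free 8-hydroxyl, and the 6,7-trans arrangement is expected from the cyclization transition state. Acylation with 19 (Et3N, DMAP) gives the tetrahydrofuran ester F3, and oxidation of the ring CH2 that is both allylic and next to oxygen (CrO3, 3,5-dimethylpyrazole, CH2Cl2) gives 20.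

2. Step 13. What may go wrong: oligomerization in place of closure of the strained ten-membered ring, or engagement of the exocyclic methylene of the lactone by the ruthenium carbene. Fallback, ring closure before the olefination, sets out from 17 (isolated when step 11 is quenched with aqueous NH4Cl before formaldehyde is added) and comes back at 21. Acylation of 17 with 19 (Et3N, DMAP) gives the α-phosphono lactone ester F4. Ring-closing metathesis with the second-generation Grubbs catalyst, now on a substrate without the exocyclic methylene, gives the macrocyclic α-phosphono lactone F5. Horner–Wadsworth–Emmons olefination (K2CO3, aqueous formaldehyde, THF) gives 21.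

3. Step 9. What may go wrong: poor site selectivity between the two alkenes that flank the C6 carbinol, or incomplete erythro selectivity. Fallback, epoxidation of a primary allylic alcohol before the vinyl group exists, sets out from 10 and comes back at 14. Deprotonation of 10 (n-BuLi, THF, −78 °C) and addition to paraformaldehyde gives the primary propargylic alcohol F6. NaAlH2(OCH2CH2OMe)2 gives the (E)-allylic alcohol F7. Sharpless epoxidation (Ti(OiPr)4, D-(−)-diisopropyl tartrate, t-BuOOH), with no second allylic alkene present, gives the primary epoxy alcohol F8. Dess–Martin oxidation gives the epoxy aldehyde F9. Addition of CH2=CHMgBr (THF, −78 °C) is expected to favour the erythro (Felkin–Anh) carbinol 14; a diastereomer separation would be needed.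

**Further compounds**

F1 | step 11 | propargyl ether of 14: (2R,3S)-2-[(1R)-1-(prop-2-yn-1-yloxy)prop-2-en-1-yl]-3-{(1S,2E)-1-[(tert-butyldimethylsilyl)oxy]-2-(1,3-dioxolan-2-yl)-6-methylhepta-2,6-dien-1-yl}oxirane | C#CCO[C@H](C=C)[C@H]1O[C@@H]1[C@@H](O[Si](C)(C)C(C)(C)C)/C(C2OCCO2)=C\CCC(C)=C
F2 | step 11 | (1S,2S,3E)-2-[(tert-butyldimethylsilyl)oxy]-3-(1,3-dioxolan-2-yl)-1-[(2R,3R)-2-ethenyl-4-methylideneoxolan-3-yl]-7-methylocta-3,7-dien-1-ol | C=C1CO[C@H](C=C)[C@H]1[C@H](O)[C@@H](O[Si](C)(C)C(C)(C)C)/C(C2OCCO2)=C\CCC(C)=C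
F3 | step 11 | (1S,2S,3E)-2-[(tert-butyldimethylsilyl)oxy]-3-(1,3-dioxolan-2-yl)-1-[(2R,3S)-2-ethenyl-4-methylideneoxolan-3-yl]-7-methylocta-3,7-dien-1-yl (2S)-2-methylbutanoate | C=C1CO[C@H](C=C)[C@H]1[C@H](OC(=O)[C@@H](C)CC)[C@@H](O[Si](C)(C)C(C)(C)C)/C(C2OCCO2)=C\CCC(C)=C
F4 | step 13 | (2S)-2-methylbutanoate of 17 at O8 (α-phosphono lactone ester; C11 epimers) | CCOP(=O)(OCC)C1C(=O)O[C@H](C=C)[C@H]1[C@H](OC(=O)[C@@H](C)CC)[C@@H](O[Si](C)(C)C(C)(C)C)/C(C2OCCO2)=C\CCC(C)=C
F5 | step 13 | macrocyclic α-phosphono lactone: analogue of 21 with a diethoxyphosphoryl group and H on C11 in place of the methylidene (C11 epimers) | CCOP(=O)(OCC)C1C(=O)O[C@@H]2/C=C(/C)CC/C=C(/C3OCCO3)[C@H](O[Si](C)(C)C(C)(C)C)[C@@H](OC(=O)[C@@H](C)CC)[C@@H]12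
F6 | step 9 | (4R,5E)-4-[(tert-butyldimethylsilyl)oxy]-5-(1,3-dioxolan-2-yl)-9-methyldeca-5,9-dien-2-yn-1-ol | C=C(C)CC/C=C(\[C@H](O[Si](C)(C)C(C)(C)C)C#CCO)C1OCCO1
F7 | step 9 | (2E,4R,5E)-4-[(tert-butyldimethylsilyl)oxy]-5-(1,3-dioxolan-2-yl)-9-methyldeca-2,5,9-trien-1-ol | OC/C=C/[C@@H](O[Si](C)(C)C(C)(C)C)/C(C1OCCO1)=C\CCC(C)=C
F8 | step 9 | trans-epoxy alcohol: [3-{(1S,2E)-1-[(tert-butyldimethylsilyl)oxy]-2-(1,3-dioxolan-2-yl)-6-methylhepta-2,6-dien-1-yl}oxiran-2-yl]methanol with the epoxide configured as in 14 | OC[C@H]1O[C@@H]1[C@@H](O[Si](C)(C)C(C)(C)C)/C(C2OCCO2)=C\CCC(C)=C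
F9 | step 9 | trans-epoxy aldehyde: 3-{(1S,2E)-1-[(tert-butyldimethylsilyl)oxy]-2-(1,3-dioxolan-2-yl)-6-methylhepta-2,6-dien-1-yl}oxirane-2-carbaldehyde with the epoxide configured as in 14 | O=C[C@H]1O[C@@H]1[C@@H](O[Si](C)(C)C(C)(C)C)/C(C2OCCO2)=C\CCC(C)=C
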